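**Remark on conventions and one change of spectator group.** Ring atoms carry labdane numbers (C1–C20) throughout, also in the monocyclic intermediates. The C15 oxygen is carried as a tert-butyldimethylsilyl ether through the key step, so the key-step precursor is 26 and its product is 27; both acetates are installed in the last step.

## Analysis of the target

The target is a labdane of the enantio series: a trans-fused decalin (ring A = C1–C5/C10, ring B = C5–C10) with a trisubstituted C7=C8 alkene, an angular methyl C20 on C10, a gem-dimethyl carbon C4 and a five-carbon chain on C9 that ends in a primary acetate at C15. Three contiguous stereocentres sit on ring B (C5, C9, C10): H5 and H9 lie on the face opposite C20, and the side chain is equatorial and cis to C20. Ring A carries a cis-2,3-diol with both oxygens anti to C20 (C2–O equatorial and acetylated, C3–OH axial and free), and C13 is an isolated (S) centre that no ring can control. The sensitive points are the cis hydroxy-acetate pair (acyl migration under base), the trisubstituted alkene (oxidants, acid-induced shift to C8=C9) and the need to tell two secondary hydroxyls apart. The synthesis is hard because C10 is quaternary between two stereocentres, C3 is a neopentyl carbinol next to quaternary C4, and C13 is remote. The strategy rests on the C2–C3 bond: both carbons bear oxygen, one hangs on C4 and the other on the C1 methylene of C10, so this bond can be made last from two aldehydes, creating both carbinol centres as ring A closes.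

## Retrosynthetic reasoning

**Acetates.** Target 29 is cut at both ester C–O bonds to triol 28, which comes from silyl ether 27. Acylating last avoids carrying an acetate through organometallic and dissolving-metal steps; the forward reaction must acylate the primary C15 and equatorial C2 hydroxyls and spare the axial C3 hydroxyl next to C4.

**C2–C3 (key disconnection).** Diol 27 is cut between the two carbinol carbons to dialdehyde 26. No other ring A bond gives two identical, oxygen-bearing termini, and a cut at C3–C4 or C1–C10 would require bond formation at a quaternary carbon. The forward reductive coupling must close a six-membered ring and deliver the cis-diol on the face opposite C20.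

**C7=C8 alkene and the C2 aldehyde.** 26 is traced to enol triflate 25, and its C2 aldehyde to the prenyl group of 23. Cleaving the prenyl alkene while C7=C8 is still masked as an electron-poor enol triflate removes the problem of distinguishing two trisubstituted alkenes. The triflate is then reduced to the alkene at its fixed position.

**C4 and the C3 aldehyde.** The quaternary aldehyde of 23 is cut at the C4–methyl bond to aldehyde 21, which comes via alcohol 20 from the isopropenyl group of 18. The forward steps (anti-Markovnikov hydroboration, oxidation, enolate methylation) must touch only the 1,1-disubstituted alkene and the single acidic C4–H.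

**C9–H.** Enol triflate 18 comes from enone 16 by reductive enolate formation. The cut is at C9–H because protonation of a β-carbanion places hydrogen axially, anti to the C10 methyl, and leaves the enolate fixed at C7/C8 for trapping.

**C9–C11.** Enone 16 is cut to ketone 12 and iodide 6 through tertiary allylic alcohol 15. The side chain is added to the C9 carbonyl and the oxygen is shifted from C9 to C7 by oxidative transposition; the carbonyl that carried the nucleophile thus becomes the stereocentre-to-be.

**C10.** Ketone 12 is cut at the C10–prenyl and C10–methyl bonds back to 9 and then to (S)-carvone 7 and prenyl bromide 10. The order (methyl first, prenyl second) puts the larger group trans to the isopropenyl group, which is the C5/C10 relation of a trans-decalin.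

**C13.** Iodide 6 is traced through 5, 4, 3 and 2 to prochiral diester 1. An enzymatic desymmetrisation sets the only stereocentre, and the order in which the two termini are reduced decides which end becomes C15.

## Alternatives that were turned down

**Alternative 1:** Ring A is disconnected at C3–C4 and C3–C18 of a cyclopropane-fused ketone. In the forward sense a copper carbenoid, generated from diazo ketone A1 with loss of the diazo nitrogen, adds to the isopropenyl group on C5 and gives tricyclic diketone A2.
- For it: ring A, the C4 quaternary carbon and the C2 oxygen appear in one step from a carvone derivative only a few steps old. Both carbons of the isopropenyl group are used without the three-step homologation needed here. On speed to the bicyclic skeleton this alternative is stronger.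
- Against it: A2 has no oxygen at C3. After reductive opening of the cyclopropane (which must break C3–C18 and not C3–C4, under conditions that would also reduce the ring B enone), the C2 ketone enolises more easily toward C1 than toward the neopentyl C3. The axial C3 hydroxyl and equatorial C2 hydroxyl would then have to be set in separate redox steps, and two ketones (C2, C9) must be distinguished when the side chain is added.
- Comparison: the chosen route spends more steps before ring closure, but the closure itself delivers both oxygens and their cis relation.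

**Alternative 2:** Both rings are disconnected at C5–C10 and C8–C9. On heating, acyclic triene A3 (a (Z)-alkylidene ester joined through C1–C4 to a 2-silyloxy diene) undergoes an intramolecular Diels–Alder reaction to decalin A4.
- For it: two rings, two C–C bonds and four stereocentres form in one step, and the diol arrives as an acetonide from the chiral pool. In bonds formed per step it is clearly stronger.
- Against it: the dienophile carbon that becomes C10 is fully substituted, so the cycloaddition needs forcing conditions that a silyl enol ether diene tolerates poorly. Facial and endo/exo control rest on the tether acetonide alone. The C20 ester must then be reduced to a methyl group at a neopentyl position (about three steps), the C8 centre is made only to be destroyed, and the C6=C7 enol ether must be converted into the C7=C8 alkene by hydrolysis, regioselective enolisation, triflation and reduction. The (Z)-alkene of A3 also requires a controlled olefination.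
- Comparison: the chosen route takes C5 and C10 from carvone chemistry with well-understood facial control and never carries a carbon in the wrong oxidation state.

**Alternative 3:** Ring B is disconnected at C7–C8 and C9–C10. Ring A diene A5 and side-chain ynone A6 combine in an intermolecular Diels–Alder reaction to cyclohexadiene A7.
- For it: two fragments of similar size are joined late, the side chain arrives complete with C13 and C15, and the ring A diol is set early on a simple cyclohexene. In convergence and longest linear sequence it is stronger.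
- Against it: the diene terminus C10 is fully substituted, and the vinyl group on C5 sits between the C4 gem-dimethyl and the C10 methyl, which twists the diene out of the s-cis form. The new C9–C10 bond joins two hindered carbons, and the face of attack is controlled only by the distant acetonide. Afterwards C5=C6 must be reduced to a trans ring fusion, the C8=C9 enone must be deconjugated to C7=C8 with control at C9, and the C11 ketone must be removed, so C5, C9 and C10 all depend on uncertain steps after the cycloaddition.
- Comparison: the chosen route is longer and linear in ring B, but each of these three centres is set by a reaction whose facial preference can be argued from the substrate.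

Key step: step 16

## Route

Step 1
Reactants: 1 dimethyl 3-methylpentanedioate (dimethyl 3-methylglutarate)
Product: 2 (3R)-5-methoxy-3-methyl-5-oxopentanoic acid
Conditions: pig liver esterase, aq. phosphate buffer (pH 7), 20% MeOH, 0 °C
Reagents that add atoms: water, O
Why: Enzymatic desymmetrisation of a prochiral diester: the esterase hydrolyses one enantiotopic ester arm and should give the (R)-half-ester, which fixes C13; if needed the enantiomeric purity can be raised by crystallising an amine salt.

Step 2
Reactants: 2 (3R)-5-methoxy-3-methyl-5-oxopentanoic acid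
Product: 3 methyl (3R)-5-hydroxy-3-methylpentanoate
Conditions: BH3·SMe2, THF, −10 °C → rt
Reagents that add atoms: none
Why: Chemoselective borane reduction: the free acid is reduced through an acyloxyborane much faster than the ester, so the acid carbon becomes C15; the crude hydroxy ester is silylated at once to forestall lactonisation.

Step 3
Reactants: 3 methyl (3R)-5-hydroxy-3-methylpentanoate
Product: 4 methyl (3R)-5-[(tert-butyldimethylsilyl)oxy]-3-methylpentanoate
Conditions: TBSCl, imidazole, DMF, 0 °C → rt
Reagents that add atoms: tert-butyldimethylsilyl chloride, CC(C)(C)[Si](C)(C)Cl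
Why: Standard silylation of a primary alcohol; the silyl ether is chosen because it must survive an organolithium, a dissolving metal, tert-butoxide, ozone and divalent samarium.

Step 4
Reactants: 4 methyl (3R)-5-[(tert-butyldimethylsilyl)oxy]-3-methylpentanoate
Product: 5 (3S)-5-[(tert-butyldimethylsilyl)oxy]-3-methylpentan-1-ol
Conditions: i-Bu2AlH (2.2 equiv), CH2Cl2, −78 → 0 °C
Reagents that add atoms: none
Why: Hydride reduction of the ester to the primary alcohol; the stereocentre is untouched (the descriptor changes only because the priorities change).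

Step 5
Reactants: 5 (3S)-5-[(tert-butyldimethylsilyl)oxy]-3-methylpentan-1-ol
Product: 6 tert-butyl{[(3R)-5-iodo-3-methylpentyl]oxy}dimethylsilane
Conditions: I2, PPh3, imidazole, CH2Cl2, 0 °C → rt
Reagents that add atoms: iodine, II
Why: Appel-type iodination: the alkoxyphosphonium ion is displaced by iodide in an SN2 reaction at the primary carbon that will become C11.

Step 6
Reactants: 7 (S)-carvone
Product: 9 (5S)-2,6-dimethyl-5-(prop-1-en-2-yl)cyclohex-2-en-1-one (mixture at C6), via lithium dienolate 8 (not isolated)
Conditions: LiN(iPr)2, THF, −78 °C; MeI, −78 → 0 °C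
Reagents that add atoms: iodomethane, CI
Why: Kinetic α'-deprotonation of the enone gives the cross-conjugated enolate, which is C-methylated (enolate alkylation); the new centre is re-enolised in step 7, so its configuration does not matter.

Step 7
Reactants: 9 (5S)-2,6-dimethyl-5-(prop-1-en-2-yl)cyclohex-2-en-1-one; 10 1-bromo-3-methylbut-2-ene (prenyl bromide)
Product: 12 (5R,6R)-2,6-dimethyl-6-(3-methylbut-2-en-1-yl)-5-(prop-1-en-2-yl)cyclohex-2-en-1-one, via lithium enolate 11 (not isolated)
Conditions: LiN(iPr)2, THF, −78 °C; 10, DMPU, −78 → −20 °C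
Reagents that add atoms: none
Why: Second α'-alkylation of a ketone enolate: the allylic bromide approaches the tetrasubstituted enolate on the face opposite the adjacent isopropenyl group, so the prenyl group ends up trans and the methyl (C20) cis to the C5 substituent, which is the C5/C10 relation of the trans-decalin.

Step 8
Reactants: 6 tert-butyl{[(3R)-5-iodo-3-methylpentyl]oxy}dimethylsilane; 12 (5R,6R)-2,6-dimethyl-6-(3-methylbut-2-en-1-yl)-5-(prop-1-en-2-yl)cyclohex-2-en-1-one
Product: 15 (5R,6R)-1-{(3S)-5-[(tert-butyldimethylsilyl)oxy]-3-methylpentyl}-2,6-dimethyl-6-(3-methylbut-2-en-1-yl)-5-(prop-1-en-2-yl)cyclohex-2-en-1-ol (mixture at C1), via alkyllithium 13 (not isolated), via alkylcerium dichloride 14 (not isolated)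
Conditions: 6, t-BuLi (2.1 equiv), Et2O–pentane, −78 °C; CeCl3, THF, −78 °C; then 12, −78 → −30 °C
Reagents that add atoms: none
Why: Iodine–lithium exchange, transmetalation to the less basic and more oxophilic organocerium, and 1,2-addition to the hindered enone, which has no α'-hydrogen; the carbinol configuration is irrelevant because C9 becomes trigonal in step 9.

Step 9
Reactants: 15 (5R,6R)-1-{(3S)-5-[(tert-butyldimethylsilyl)oxy]-3-methylpentyl}-2,6-dimethyl-6-(3-methylbut-2-en-1-yl)-5-(prop-1-en-2-yl)cyclohex-2-en-1-ol
Product: 16 (4R,5R)-3-{(3S)-5-[(tert-butyldimethylsilyl)oxy]-3-methylpentyl}-2,4-dimethyl-4-(3-methylbut-2-en-1-yl)-5-(prop-1-en-2-yl)cyclohex-2-en-1-one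
Conditions: pyridinium chlorochromate, NaOAc, 4 Å molecular sieves, CH2Cl2, rt
Reagents that add atoms: pyridinium chlorochromate, [O-][Cr](=O)(=O)Cl.c1cc[nH+]cc1
Why: Babler–Dauben oxidative transposition: the chromate ester of the tertiary allylic alcohol undergoes a [3,3] shift to C7 and is oxidised there, which moves the oxygen from C9 to C7 and the alkene to C8=C9.

Step 10
Reactants: 16 (4R,5R)-3-{(3S)-5-[(tert-butyldimethylsilyl)oxy]-3-methylpentyl}-2,4-dimethyl-4-(3-methylbut-2-en-1-yl)-5-(prop-1-en-2-yl)cyclohex-2-en-1-one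
Product: 18 (3S,4R,5R)-3-{(3S)-5-[(tert-butyldimethylsilyl)oxy]-3-methylpentyl}-2,4-dimethyl-4-(3-methylbut-2-en-1-yl)-5-(prop-1-en-2-yl)cyclohex-1-en-1-yl trifluoromethanesulfonate, via lithium enolate 17 (not isolated)
Conditions: Li, NH3(l)–THF, t-BuOH (1 equiv), −78 °C; isoprene; NH3 evaporated; PhNTf2, THF, −78 °C → rt
Reagents that add atoms: N-phenylbis(trifluoromethanesulfonimide), O=S(=O)(N(c1ccccc1)S(=O)(=O)C(F)(F)F)C(F)(F)F
Why: Dissolving-metal (Birch-type) enone reduction with regiospecific enolate trapping: the β-carbanion at C9 is protonated axially on the face opposite the pseudo-axial C10 methyl, in the half-chair that keeps the isopropenyl and prenyl groups equatorial, so the side chain becomes equatorial and cis to C20 as in 8-en-7-ones of the decalin series; O-triflation of enolate 17 fixes the future alkene at C7=C8.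

Step 11
Reactants: 18 (3S,4R,5R)-3-{(3S)-5-[(tert-butyldimethylsilyl)oxy]-3-methylpentyl}-2,4-dimethyl-4-(3-methylbut-2-en-1-yl)-5-(prop-1-en-2-yl)cyclohex-1-en-1-yl trifluoromethanesulfonate
Product: 20 (3S,4R,5R)-3-{(3S)-5-[(tert-butyldimethylsilyl)oxy]-3-methylpentyl}-5-(1-hydroxypropan-2-yl)-2,4-dimethyl-4-(3-methylbut-2-en-1-yl)cyclohex-1-en-1-yl trifluoromethanesulfonate (mixture at C4), via B-alkyl-9-BBN adduct 19 (not isolated)
Conditions: 9-BBN, THF, 0 °C → rt; NaBO3·4H2O, THF–H2O, rt
Reagents that add atoms: sodium perborate, [Na+].[Na+].O[B-]1(O)OO[B-](O)(O)OO1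
Why: Hydroboration–oxidation: 9-BBN adds anti-Markovnikov to the 1,1-disubstituted alkene and ignores the trisubstituted prenyl alkene and the electron-poor tetrasubstituted enol triflate; perborate is a mild enough oxidant for the triflate, and the C4 epimers converge in step 13.

Step 12
Reactants: 20 (3S,4R,5R)-3-{(3S)-5-[(tert-butyldimethylsilyl)oxy]-3-methylpentyl}-5-(1-hydroxypropan-2-yl)-2,4-dimethyl-4-(3-methylbut-2-en-1-yl)cyclohex-1-en-1-yl trifluoromethanesulfonate
Product: 21 (3S,4R,5R)-3-{(3S)-5-[(tert-butyldimethylsilyl)oxy]-3-methylpentyl}-2,4-dimethyl-4-(3-methylbut-2-en-1-yl)-5-(1-oxopropan-2-yl)cyclohex-1-en-1-yl trifluoromethanesulfonate (mixture at C4)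
Conditions: Dess–Martin periodinane, NaHCO3, CH2Cl2, 0 °C → rt
Reagents that add atoms: none
Why: Dess–Martin oxidation of a primary alcohol to the aldehyde under buffered, non-epimerising conditions that leave the silyl ether, alkene and triflate alone.

Step 13
Reactants: 21 (3S,4R,5R)-3-{(3S)-5-[(tert-butyldimethylsilyl)oxy]-3-methylpentyl}-2,4-dimethyl-4-(3-methylbut-2-en-1-yl)-5-(1-oxopropan-2-yl)cyclohex-1-en-1-yl trifluoromethanesulfonate
Product: 23 (3S,4S,5S)-3-{(3S)-5-[(tert-butyldimethylsilyl)oxy]-3-methylpentyl}-2,4-dimethyl-4-(3-methylbut-2-en-1-yl)-5-(2-methyl-1-oxopropan-2-yl)cyclohex-1-en-1-yl trifluoromethanesulfonate, via potassium enolate 22 (not isolated)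
Conditions: MeI (excess), KOtBu (1.2 equiv, added slowly), THF, −20 → 0 °C
Reagents that add atoms: iodomethane, CI
Why: α-Alkylation of an α-branched aldehyde enolate: C4–H is the only acidic hydrogen, and C-methylation gives the gem-dimethyl quaternary carbon and removes the C4 stereocentre; adding the base to substrate plus excess MeI keeps free alkoxide away from the enol triflate.

Step 14
Reactants: 23 (3S,4S,5S)-3-{(3S)-5-[(tert-butyldimethylsilyl)oxy]-3-methylpentyl}-2,4-dimethyl-4-(3-methylbut-2-en-1-yl)-5-(2-methyl-1-oxopropan-2-yl)cyclohex-1-en-1-yl trifluoromethanesulfonate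
Product: 25 (3S,4S,5S)-3-{(3S)-5-[(tert-butyldimethylsilyl)oxy]-3-methylpentyl}-2,4-dimethyl-5-(2-methyl-1-oxopropan-2-yl)-4-(2-oxoethyl)cyclohex-1-en-1-yl trifluoromethanesulfonate, via secondary ozonide 24 (not isolated)
Conditions: O3, CH2Cl2, −78 °C (Sudan red 7B end point); PPh3, −78 °C → rt
Reagents that add atoms: ozone, [O-][O+]=O
Why: Ozonolysis with reductive work-up: ozone attacks the electron-rich prenyl alkene, while the tetrasubstituted alkene bearing the strongly withdrawing triflate is inert at −78 °C when addition stops at the indicator end point; the phosphine reduces the ozonide to the C2 aldehyde.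

Step 15
Reactants: 25 (3S,4S,5S)-3-{(3S)-5-[(tert-butyldimethylsilyl)oxy]-3-methylpentyl}-2,4-dimethyl-5-(2-methyl-1-oxopropan-2-yl)-4-(2-oxoethyl)cyclohex-1-en-1-yl trifluoromethanesulfonate
Product: 26 2-[(1S,5R,6S)-5-{(3S)-5-[(tert-butyldimethylsilyl)oxy]-3-methylpentyl}-4,6-dimethyl-6-(2-oxoethyl)cyclohex-3-en-1-yl]-2-methylpropanal (15-silyloxy-2,3-seco-ent-labd-7-ene-2,3-dial)
Conditions: Pd(OAc)2 (cat.), PPh3, HCO2H, Bu3N, DMF, 60 °C
Reagents that add atoms: none
Why: Palladium-catalysed formate reduction of an enol triflate (oxidative addition to zerovalent palladium, formate exchange, decarboxylation, reductive elimination) puts hydrogen on C7 and reveals the C7=C8 alkene in its fixed position; aldehydes are tolerated in the buffered medium, and 26 is used without storage.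

Step 16
Reactants: 26 2-[(1S,5R,6S)-5-{(3S)-5-[(tert-butyldimethylsilyl)oxy]-3-methylpentyl}-4,6-dimethyl-6-(2-oxoethyl)cyclohex-3-en-1-yl]-2-methylpropanal
Product: 27 (2S,3R,5S,9R,10S,13S)-15-[(tert-butyldimethylsilyl)oxy]labd-7-ene-2,3-diol (ent-labdane series; cis-2,3-diol with both oxygens anti to C20)
Conditions: SmI2 (3 equiv, 0.1 M in THF), t-BuOH, THF, −78 °C → rt, high dilution
Reagents that add atoms: none
Why: SmI2 transfers one electron to each aldehyde (the unhindered C2 carbonyl first) and the two ketyls, both bound to oxophilic trivalent samarium, join carbon to carbon; the closest known reaction type is the SmI2-mediated intramolecular pinacol coupling of 1,6-dialdehydes to cis-cyclohexane-1,2-diols. Ring A closes in a six-membered mode by forming C2–C3 between the C1 arm on C10 and the C4 arm on C5, which are trans-diequatorial on ring B and so within reach in a chair-like transition state. The cis relation of the C2 and C3 oxygens follows from the samarium bridge that holds both oxygens on the same side while the bond forms. Of the two cis arrangements the one with both oxygens anti to C20 (C2–O equatorial, C3–O axial) is expected, because the other would put the C2 oxygen axial, syn to C20 and to the axial C4 methyl. The step needs carbonyl–carbonyl coupling to win over ketyl addition to the C7=C8 alkene, over simple reduction and over intermolecular coupling: an unactivated trisubstituted alkene is a poor ketyl acceptor without HMPA, t-BuOH is the only proton source, and high dilution favours ring closure. The C3 aldehyde cannot enolise and the silyl ether is inert, so no aldol or elimination pathway competes.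

Step 17
Reactants: 27 (2S,3R,5S,9R,10S,13S)-15-[(tert-butyldimethylsilyl)oxy]labd-7-ene-2,3-diol
Product: 28 (2S,3R,5S,9R,10S,13S)-labd-7-ene-2,3,15-triol
Conditions: Bu4NF, THF, 0 °C → rt
Reagents that add atoms: none
Why: Fluoride-mediated desilylation, driven by the strength of the Si–F bond; nothing else in the molecule responds to fluoride.

Step 18
Reactants: 28 (2S,3R,5S,9R,10S,13S)-labd-7-ene-2,3,15-triol
Product: 29 (2S,3R,5S,9R,10S,13S)-3-hydroxylabd-7-ene-2,15-diyl diacetate (target, CNP0144124.1)
Conditions: Ac2O (2.2 equiv), pyridine, 0 °C → rt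
Reagents that add atoms: acetic anhydride, CC(=O)OC(C)=O
Why: Selective acylation: the primary C15 hydroxyl and the equatorial C2 hydroxyl are esterified, while the axial C3 hydroxyl next to the C4 gem-dimethyl reacts much more slowly without an acyl-transfer catalyst; limiting the anhydride guards against a third acylation.

## Compound list

1 | dimethyl 3-methylpentanedioate | COC(=O)CC(C)CC(=O)OC | starting material
2 | (3R)-5-methoxy-3-methyl-5-oxopentanoic acid | OC(=O)C[C@@H](C)CC(=O)OC | intermediate
3 | methyl (3R)-5-hydroxy-3-methylpentanoate | OCC[C@@H](C)CC(=O)OC | intermediate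
4 | methyl (3R)-5-[(tert-butyldimethylsilyl)oxy]-3-methylpentanoate | CC(C)(C)[Si](C)(C)OCC[C@@H](C)CC(=O)OC | intermediate
5 | (3S)-5-[(tert-butyldimethylsilyl)oxy]-3-methylpentan-1-ol | CC(C)(C)[Si](C)(C)OCC[C@@H](C)CCO | intermediate
6 | tert-butyl{[(3R)-5-iodo-3-methylpentyl]oxy}dimethylsilane | CC(C)(C)[Si](C)(C)OCC[C@@H](C)CCI | intermediate
7 | (S)-carvone, (5S)-2-methyl-5-(prop-1-en-2-yl)cyclohex-2-en-1-one | CC1=CC[C@@H](CC1=O)C(C)=C | starting material
8 | lithium (3S)-6-methyl-3-(prop-1-en-2-yl)cyclohexa-1,5-dien-1-olate (not isolated) | [Li]OC1=C[C@@H](C(C)=C)CC=C1C | intermediate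
9 | (5S)-2,6-dimethyl-5-(prop-1-en-2-yl)cyclohex-2-en-1-one (mixture at C6) | O=C1C(C)=CC[C@H](C(C)=C)C1C | intermediate
10 | 1-bromo-3-methylbut-2-ene (prenyl bromide) | CC(C)=CCBr | starting material
11 | lithium (3R)-2,6-dimethyl-3-(prop-1-en-2-yl)cyclohexa-1,5-dien-1-olate (not isolated) | [Li]OC1=C(C)[C@@H](C(C)=C)CC=C1C | intermediate
12 | (5R,6R)-2,6-dimethyl-6-(3-methylbut-2-en-1-yl)-5-(prop-1-en-2-yl)cyclohex-2-en-1-one | O=C1C(C)=CC[C@H](C(C)=C)[C@@]1(C)CC=C(C)C | intermediate
13 | {(3S)-5-[(tert-butyldimethylsilyl)oxy]-3-methylpentyl}lithium (not isolated) | CC(C)(C)[Si](C)(C)OCC[C@@H](C)CC[Li] | intermediate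
14 | {(3R)-5-[(tert-butyldimethylsilyl)oxy]-3-methylpentyl}cerium dichloride (not isolated) | CC(C)(C)[Si](C)(C)OCC[C@@H](C)CC[Ce](Cl)Cl | intermediate
15 | (5R,6R)-1-{(3S)-5-[(tert-butyldimethylsilyl)oxy]-3-methylpentyl}-2,6-dimethyl-6-(3-methylbut-2-en-1-yl)-5-(prop-1-en-2-yl)cyclohex-2-en-1-ol (mixture at C1) | CC(C)(C)[Si](C)(C)OCC[C@@H](C)CCC1(O)C(C)=CC[C@H](C(C)=C)[C@@]1(C)CC=C(C)C | intermediate
16 | (4R,5R)-3-{(3S)-5-[(tert-butyldimethylsilyl)oxy]-3-methylpentyl}-2,4-dimethyl-4-(3-methylbut-2-en-1-yl)-5-(prop-1-en-2-yl)cyclohex-2-en-1-one | CC(C)(C)[Si](C)(C)OCC[C@@H](C)CCC1=C(C)C(=O)C[C@H](C(C)=C)[C@@]1(C)CC=C(C)C | intermediate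
17 | lithium (3S,4R,5R)-3-{(3S)-5-[(tert-butyldimethylsilyl)oxy]-3-methylpentyl}-2,4-dimethyl-4-(3-methylbut-2-en-1-yl)-5-(prop-1-en-2-yl)cyclohex-1-en-1-olate (not isolated) | CC(C)(C)[Si](C)(C)OCC[C@@H](C)CC[C@@H]1C(C)=C(O[Li])C[C@H](C(C)=C)[C@@]1(C)CC=C(C)C | intermediate
18 | (3S,4R,5R)-3-{(3S)-5-[(tert-butyldimethylsilyl)oxy]-3-methylpentyl}-2,4-dimethyl-4-(3-methylbut-2-en-1-yl)-5-(prop-1-en-2-yl)cyclohex-1-en-1-yl trifluoromethanesulfonate | CC(C)(C)[Si](C)(C)OCC[C@@H](C)CC[C@@H]1C(C)=C(OS(=O)(=O)C(F)(F)F)C[C@H](C(C)=C)[C@@]1(C)CC=C(C)C | intermediate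
19 | B-alkyl-9-borabicyclo[3.3.1]nonane adduct of 18 at the isopropenyl CH2 (mixture at C4; not isolated) | CC(C)(C)[Si](C)(C)OCC[C@@H](C)CC[C@@H]1C(C)=C(OS(=O)(=O)C(F)(F)F)C[C@H](C(C)CB2C3CCCC2CCC3)[C@@]1(C)CC=C(C)C | intermediate
20 | (3S,4R,5R)-3-{(3S)-5-[(tert-butyldimethylsilyl)oxy]-3-methylpentyl}-5-(1-hydroxypropan-2-yl)-2,4-dimethyl-4-(3-methylbut-2-en-1-yl)cyclohex-1-en-1-yl trifluoromethanesulfonate (mixture at C4) | CC(C)(C)[Si](C)(C)OCC[C@@H](C)CC[C@@H]1C(C)=C(OS(=O)(=O)C(F)(F)F)C[C@H](C(C)CO)[C@@]1(C)CC=C(C)C | intermediate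
21 | (3S,4R,5R)-3-{(3S)-5-[(tert-butyldimethylsilyl)oxy]-3-methylpentyl}-2,4-dimethyl-4-(3-methylbut-2-en-1-yl)-5-(1-oxopropan-2-yl)cyclohex-1-en-1-yl trifluoromethanesulfonate (mixture at C4) | CC(C)(C)[Si](C)(C)OCC[C@@H](C)CC[C@@H]1C(C)=C(OS(=O)(=O)C(F)(F)F)C[C@H](C(C)C=O)[C@@]1(C)CC=C(C)C | intermediate
22 | potassium enolate of aldehyde 21 (C4=C3–OK; not isolated) | CC(C)(C)[Si](C)(C)OCC[C@@H](C)CC[C@@H]1C(C)=C(OS(=O)(=O)C(F)(F)F)C[C@H](C(C)=CO[K])[C@@]1(C)CC=C(C)C | intermediate
23 | (3S,4S,5S)-3-{(3S)-5-[(tert-butyldimethylsilyl)oxy]-3-methylpentyl}-2,4-dimethyl-4-(3-methylbut-2-en-1-yl)-5-(2-methyl-1-oxopropan-2-yl)cyclohex-1-en-1-yl trifluoromethanesulfonate | CC(C)(C)[Si](C)(C)OCC[C@@H](C)CC[C@@H]1C(C)=C(OS(=O)(=O)C(F)(F)F)C[C@H](C(C)(C)C=O)[C@@]1(C)CC=C(C)C | intermediate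
24 | secondary ozonide of 23 (5,5-dimethyl-1,2,4-trioxolan-3-ylmethyl group on C10; mixture at the ozonide carbon; not isolated) | CC(C)(C)[Si](C)(C)OCC[C@@H](C)CC[C@@H]1C(C)=C(OS(=O)(=O)C(F)(F)F)C[C@H](C(C)(C)C=O)[C@@]1(C)CC2OOC(C)(C)O2 | intermediate
25 | (3S,4S,5S)-3-{(3S)-5-[(tert-butyldimethylsilyl)oxy]-3-methylpentyl}-2,4-dimethyl-5-(2-methyl-1-oxopropan-2-yl)-4-(2-oxoethyl)cyclohex-1-en-1-yl trifluoromethanesulfonate | CC(C)(C)[Si](C)(C)OCC[C@@H](C)CC[C@@H]1C(C)=C(OS(=O)(=O)C(F)(F)F)C[C@H](C(C)(C)C=O)[C@@]1(C)CC=O | intermediate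
26 | 2-[(1S,5R,6S)-5-{(3S)-5-[(tert-butyldimethylsilyl)oxy]-3-methylpentyl}-4,6-dimethyl-6-(2-oxoethyl)cyclohex-3-en-1-yl]-2-methylpropanal | CC(C)(C)[Si](C)(C)OCC[C@@H](C)CC[C@@H]1C(C)=CC[C@H](C(C)(C)C=O)[C@@]1(C)CC=O | intermediate
27 | (2S,3R,5S,9R,10S,13S)-15-[(tert-butyldimethylsilyl)oxy]labd-7-ene-2,3-diol | CC(C)(C)[Si](C)(C)OCC[C@@H](C)CC[C@@H]1C(C)=CC[C@@H]2C(C)(C)[C@@H](O)[C@@H](O)C[C@@]12C | intermediate
28 | (2S,3R,5S,9R,10S,13S)-labd-7-ene-2,3,15-triol | OCC[C@@H](C)CC[C@@H]1C(C)=CC[C@@H]2C(C)(C)[C@@H](O)[C@@H](O)C[C@@]12C | intermediate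
29 | (2S,3R,5S,9R,10S,13S)-3-hydroxylabd-7-ene-2,15-diyl diacetate | CC(=O)OCC[C@@H](C)CC[C@@H]1C(C)=CC[C@@H]2C(C)(C)[C@@H](O)[C@@H](OC(C)=O)C[C@@]12C | target

## Step count and least certain steps

Total: 18 steps. Longest linear sequence: 16 steps (steps 1–5 and 8–18, from 1); the ring B branch from 7 is 13 steps (steps 6–18).

**Step 16 (key step).** The hindered neopentyl C3 aldehyde may be reduced to the alcohol before the C–C bond forms, or the coupling may proceed through an unbridged transition state and lose cis selectivity. Fallback: the C2–C3 bond is made as an alkene and the oxygens are added afterwards, while the ring B alkene is still masked. Aldehyde 23 is methylenated with Ph3P=CH2 to the 5-(2-methylbut-3-en-2-yl) analogue of enol triflate 18 F1. Ring-closing metathesis with second-generation Grubbs catalyst (loss of 2-methylpropene) gives 15-silyloxy-ent-labda-2,7-dien-7-yl triflate F2. Dihydroxylation with OsO4 (cat.) and N-methylmorpholine N-oxide, which attacks the 2,3-alkene from the face opposite C20 and the axial C4 methyl and leaves the enol triflate alone, gives the 2,3-cis-diol enol triflate F3. Reduction with Pd(OAc)2, PPh3, HCO2H and Bu3N then returns to the route at 27.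

**Step 10.** Facial selectivity in the protonation of the C9 carbanion may be poor if the monocyclic ring populates more than one half-chair. Fallback: hydrogen is delivered to C9 as a hydride from a bulky metal and not as a proton. Enone 16 is treated with Et3SiH and catalytic RhCl(PPh3)3 (1,4-hydrosilylation from the face opposite the C10 methyl) to give the triethylsilyl enol ether of the C9-reduced ketone F4. Cleavage with MeLi in THF regenerates lithium enolate 17, which is triflated with PhNTf2, so the route is rejoined at 18.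

**Step 13.** O-methylation may compete with C-methylation at the hindered enolate carbon, and the enol triflate may be lost to free alkoxide. Fallback: the aldehyde is alkylated through an aza-enolate, which reacts at carbon at low temperature. Aldehyde 21 is condensed with 1,1-dimethylhydrazine to the N,N-dimethylhydrazone of 21 F5. Deprotonation with LiN(iPr)2 at −78 °C and methylation with MeI give the N,N-dimethylhydrazone of 23 F6, and hydrolysis with CuCl2 in buffered aqueous THF returns to the route at 23.

**Step 15.** An intramolecular aldol reaction of the 1,6-dialdehyde (C1 onto C3) may be triggered by the amine at 60 °C during the triflate reduction. Fallback: both carbonyls are kept at the alcohol level while palladium is present. Ozonolysis of 23 is worked up with NaBH4 to the 2,3-seco-2,3-diol enol triflate F7. Formate reduction with Pd(OAc)2 and PPh3 gives 15-silyloxy-2,3-seco-ent-labd-7-ene-2,3-diol F8, and a double Swern oxidation ((COCl)2, DMSO, Et3N, −78 °C) returns to the route at 26.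

**Step 18.** The third hydroxyl may be acylated, or the acetyl group may migrate from O2 to O3 on prolonged exposure to base. Fallback: the two acylations are separated and the second is directed by tin. Triol 28 is acetylated at the primary hydroxyl only (AcCl, 2,4,6-collidine, CH2Cl2, −78 °C) to (2S,3R,5S,9R,10S,13S)-2,3-dihydroxylabd-7-en-15-yl acetate F9. Heating with Bu2SnO in toluene gives the 2,3-O-dibutylstannylene acetal of F9 F10, whose equatorial C2 oxygen is acylated by AcCl at 0 °C, which returns to the route at 29.

## Further compounds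

F1 | step 16 | 3-{(3S)-5-[(tert-butyldimethylsilyl)oxy]-3-methylpentyl}-2,4-dimethyl-5-(2-methylbut-3-en-2-yl)-4-(3-methylbut-2-en-1-yl)cyclohex-1-en-1-yl trifluoromethanesulfonate (ring configuration as in 23) | CC(C)(C)[Si](C)(C)OCC[C@@H](C)CC[C@@H]1C(C)=C(OS(=O)(=O)C(F)(F)F)C[C@H](C(C)(C)C=C)[C@@]1(C)CC=C(C)C
F2 | step 16 | 15-[(tert-butyldimethylsilyl)oxy]-ent-labda-2,7-dien-7-yl trifluoromethanesulfonate (C5, C9, C10, C13 as in 27) | CC(C)(C)[Si](C)(C)OCC[C@@H](C)CC[C@@H]1C(C)=C(OS(=O)(=O)C(F)(F)F)C[C@@H]2C(C)(C)C=CC[C@@]12C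
F3 | step 16 | 15-[(tert-butyldimethylsilyl)oxy]-2,3-dihydroxy-ent-labd-7-en-7-yl trifluoromethanesulfonate (cis-2,3-diol as in 27) | CC(C)(C)[Si](C)(C)OCC[C@@H](C)CC[C@@H]1C(C)=C(OS(=O)(=O)C(F)(F)F)C[C@@H]2C(C)(C)[C@@H](O)[C@@H](O)C[C@@]12C
F4 | step 10 | triethylsilyl enol ether: tert-butyldimethylsilyl ether of (3S)-3-methyl-5-[(1S,5R,6R)-2,6-dimethyl-6-(3-methylbut-2-en-1-yl)-5-(prop-1-en-2-yl)-3-(triethylsilyloxy)cyclohex-2-en-1-yl]pentan-1-ol | CC(C)(C)[Si](C)(C)OCC[C@@H](C)CC[C@@H]1C(C)=C(O[Si](CC)(CC)CC)C[C@H](C(C)=C)[C@@]1(C)CC=C(C)C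
F5 | step 13 | (E)-N,N-dimethylhydrazone of aldehyde 21 (mixture at C4) | CC(C)(C)[Si](C)(C)OCC[C@@H](C)CC[C@@H]1C(C)=C(OS(=O)(=O)C(F)(F)F)C[C@H](C(C)/C=N/N(C)C)[C@@]1(C)CC=C(C)C
F6 | step 13 | (E)-N,N-dimethylhydrazone of aldehyde 23 | CC(C)(C)[Si](C)(C)OCC[C@@H](C)CC[C@@H]1C(C)=C(OS(=O)(=O)C(F)(F)F)C[C@H](C(C)(C)/C=N/N(C)C)[C@@]1(C)CC=C(C)C
F7 | step 15 | 3-{(3S)-5-[(tert-butyldimethylsilyl)oxy]-3-methylpentyl}-4-(2-hydroxyethyl)-5-(1-hydroxy-2-methylpropan-2-yl)-2,4-dimethylcyclohex-1-en-1-yl trifluoromethanesulfonate (ring configuration as in 25) | CC(C)(C)[Si](C)(C)OCC[C@@H](C)CC[C@@H]1C(C)=C(OS(=O)(=O)C(F)(F)F)C[C@H](C(C)(C)CO)[C@@]1(C)CCO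
F8 | step 15 | 15-[(tert-butyldimethylsilyl)oxy]-2,3-seco-ent-labd-7-ene-2,3-diol (ring configuration as in 26) | CC(C)(C)[Si](C)(C)OCC[C@@H](C)CC[C@@H]1C(C)=CC[C@H](C(C)(C)CO)[C@@]1(C)CCO
F9 | step 18 | (2S,3R,5S,9R,10S,13S)-2,3-dihydroxylabd-7-en-15-yl acetate | CC(=O)OCC[C@@H](C)CC[C@@H]1C(C)=CC[C@@H]2C(C)(C)[C@@H](O)[C@@H](O)C[C@@]12C
F10 | step 18 | 2,3-O-dibutylstannylene acetal of F9 | CC(=O)OCC[C@@H](C)CC[C@@H]1C(C)=CC[C@@H]2C(C)(C)[C@H]3O[Sn](CCCC)(CCCC)O[C@H]3C[C@@]12C
A1 | alternative 1 | (5R,6R)-6-(3-diazo-2-oxopropyl)-2,6-dimethyl-5-(prop-1-en-2-yl)cyclohex-2-en-1-one | O=C1C(C)=CC[C@H](C(C)=C)[C@@]1(C)CC(=O)C=[N+]=[N-]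
A2 | alternative 1 | tricyclic diketone: ring B enone with C9 ketone, ring A C2 ketone, cyclopropane C3–C4–C18 | O=C1C[C@@]2(C)C(=O)C(C)=CC[C@@H]2[C@@]3(C)C[C@@H]13
A3 | alternative 2 | acyclic triene: methyl (Z)-alkylidene ester (C9=C10, ester carbon C20) linked through C1–C4 (2,3-acetonide) to a (5E,7Z)-7-silyloxy diene, 15-silyl ether | C/C=C(O[Si](C)(C)C(C)(C)C)/C=C/C(C)(C)[C@@H](O3)[C@@H](OC3(C)C)C/C(C(=O)OC)=C/CC[C@H](C)CCO[Si](C)(C)C(C)(C)C
A4 | alternative 2 | trans-decalin with C20 methyl ester, C6=C7 silyl enol ether, 2,3-acetonide, 15-silyl ether | CC(C)(C)[Si](C)(C)OCC[C@@H](C)CC[C@@H]1[C@H](C)C(O[Si](C)(C)C(C)(C)C)=C[C@@H]2C(C)(C)[C@@H](O3)[C@@H](OC3(C)C)C[C@@]12C(=O)OC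
A5 | alternative 3 | cis-fused 2,2,4,4,6-pentamethyl-5-vinyl-3a,4,7,7a-tetrahydro-1,3-benzodioxole (ring A diene, C2 and C3 as in the target) | C=CC1=C(C)C[C@H](O2)[C@H](OC2(C)C)C1(C)C
A6 | alternative 3 | (5R)-7-[(tert-butyldimethylsilyl)oxy]-5-methylhept-2-yn-4-one | CC#CC(=O)C[C@H](C)CCO[Si](C)(C)C(C)(C)C
A7 | alternative 3 | 11-oxo-ent-labda-5,8-diene 2,3-acetonide 15-tert-butyldimethylsilyl ether | CC1=C(C(=O)C[C@H](C)CCO[Si](C)(C)C(C)(C)C)[C@]2(C)C[C@H](O3)[C@H](OC3(C)C)C(C)(C)C2=CC1
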